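The catalyst you charge stays in the flask in one form or another, and each unit of product costs one unit of starting material and one of reagent. So a rate is the share of catalyst at work, times what that share does with the reagent it meets.

the same everywhere: catalyst 0.00200 M

| flask | starting material | reagent | product | time |
|---|---|---|---|---|
| south | 0.400 M | 0.800 M |  |  |
| south-east | 0.200 M | 0.600 M |  |  |
| north-east | 1.20 M | 0.800 M |  |  |
| south-west | 0.400 M | 0.800 M | 0.200 M |  |
| west | 0.200 M | 0.260 M |  | 24 min |

| run | time / min | [product] / M |
|---|---|---|
| south run | 0.96 | 0.0076 |
| south run | 2.1 | 0.0171 |
| south run | 4.8 | 0.0374 |
| south run | 11 | 0.0777 |
| south run | 24 | 0.1486 |
| south-east run | 0.96 | 0.0048 |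
| south-east run | 2.1 | 0.0103 |
| south-east run | 4.8 | 0.0217 |
| south-east run | 11 | 0.0478 |
| south-east run | 24 | 0.0884 |
| north-east run | 0.96 | 0.0094 |
| north-east run | 2.1 | 0.0209 |
| north-east run | 4.8 | 0.0467 |
| north-east run | 11 | 0.0988 |
| north-east run | 24 | 0.1929 |
| south-west run | 0.96 | 0.2065 |
| south-west run | 2.1 | 0.2184 |
| south-west run | 4.8 | 0.2384 |
| south-west run | 11 | 0.2796 |
| south-west run | 24 | 0.3484 |

(standard deviation of a reading: 0.001 M)

- the exponent of [reagent] in the starting rate at the charge of the south run (at the point where two percent of the starting material have become product)
- the exponent of [starting material] in the starting rate at the charge of the south run (at the point where two percent of the starting material have become product) (one fixed amount of product, the same in the runs compared)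
- the south-east run starts with 0.200 M less of starting material and of reagent than the south run, and with no product. Compared where both hold the same amount of starting material, once fifteen percent of what the south-east run was charged with has turned into product, is the south-east run faster, slower or alike (within a tenth)?
- product in the west run at 24 min, as a share of the starting material charged
- which of these the readings show (the by-product ties up the catalyst / the catalyst wakes slowly / the second partner kills the catalyst / nothing beyond the main steps / the catalyst dies by itself)

- Overall: starting material + reagent -> product, with catalyst as catalyst.
- Constant volume, constant temperature.
- What is held in complexes is read along with the free species.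
- "The second partner" is reagent.
- An order is taken over about fifteen percent of the charge, up and down.

The north-east run holds 3.00 times the south run's starting material at equal reagent, yet by 2.1 min it has made only 1.22 times as much product. A catalyst filling up behaves this way. Take the uptake of starting material as a fast equilibrium, so that the loaded catalyst is the resting state. The ratio then gives 0.375 of the south run's charge for the half-load, the amount of starting material that keeps half of the catalyst loaded. The loaded share is the starting material remaining divided by that amount plus the half-load. The unloaded share at the south charge, 0.273, is my order in starting material, and I take reagent at the first power.

Now build up the west run. Dividing the south run's mean rate up to 2.1 min, 0.00814 M min⁻¹, by its reagent and its loaded share leaves 0.01400 min⁻¹. With the main step alone and the catalyst fully loaded, the reaction is pseudo-first-order in reagent, and the west run reaches 37.1% of its charge at 24 min.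

Next add the loading. The west half-load is 0.750 of the west charge, so only 0.571 of the catalyst starts loaded. Held at that rate, the run would reach 25.0%. Taking the rate halfway along gives 21.3%, less than the main step alone.

Then add the rest. Between 11 min and 24 min the south run turns 0.01363 min⁻¹ of its charge, while the law so far gives 0.01578 min⁻¹, so the run is slower than the law. Added product shows no such effect: by 24 min the south-west run has gained 0.1484 M and the south run has made 0.1486 M. I therefore charge the slowing to the by-product, which I take to come with each unit of product made. Read as a rival for the catalyst, it adds 0.608 to the half-load for each fraction of charge turned. The west run then comes to 21.0%, below the previous step. With 0.200 M less by-product behind it, the south-east run should be faster at equal holdings.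

The forecast gave 0.95 for reagent, 0.3 for starting material, faster, and 20.5%, and it named the catalyst dies by itself, saying the slowing “points to catalyst dying by itself”, so my reckoning differs from it on the cause and on the west figure.

The orders come out at 1.0 and 0.27, the south-east run is faster, and the west run gives 21.4%. The readings show that the by-product ties up the catalyst: fitted with nothing beyond the main steps the residual is 2.3 in units of the scatter, and with the steps below it is 0.74.

    catalyst + starting material ⇌ catalyst-substrate complex, settled at all times (7.510 M⁻¹)
    catalyst-substrate complex + reagent → product + catalyst + by-product (6.960 M⁻¹ min⁻¹)
    catalyst + by-product ⇌ catalyst-by-product complex, settled at all times (5.890 M⁻¹)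

The south-east run holds the west run's charge of starting material, so its half-load is the same 0.750 of its charge. With the by-product's 0.608 and its own reagent, that puts a quarter of the charge at 12.1 min, and the run reaches it at 11.8 min.

(The readings come from a simulation for an exercise, noise included.)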